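**Plan**
Retrosynthesis: the target is a 27-membered lactone ring (C1–C26 plus one oxygen, no stereocentre). It is cut at C13–C14, read as a former C13=C14 alkene, and at the acyl bond C1–O.
Enabling feature: these cuts split the 26 ring carbons into C1–C13 and C14–C26. Each half is the C1–C13 stretch of a natural C22 erucyl chain, whose only alkene begins at carbon 13 counted from the oxygen-bearing end.
Forward: erucic acid 1 and erucyl alcohol 2 are joined as ester 3 (C1–O–C26). The only ring is then closed by metathesis of the two internal alkenes to give 4 (C13=C14 formed), and hydrogenation gives 5.
Stereochemistry: none has to be set. The cis alkenes of 1 and 2 are consumed, and the E/Z outcome in 4 disappears in the last step.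

Key step: step 2

Remark on the chemistry: 1 and 2 are assumed to be free of chain-length and positional homologues (99% grade or better). A C18, C20 or C24 monoene with its alkene 9, 11 or 15 carbons from the head group would be folded into a ring of another size.

**Step 1**
Reactants: 1 erucic acid, (13Z)-docos-13-enoic acid; 2 erucyl alcohol, (13Z)-docos-13-en-1-ol
Product: 3 erucyl erucate, (13Z)-docos-13-en-1-yl (13Z)-docos-13-enoate
Conditions: 1 and 2 (1:1), p-TsOH·H2O (5 mol%), toluene, reflux, water separator; NaHCO3 wash; filtration through activated neutral Al2O3 (hexane)
Reagents that add atoms: none
Why: Fischer esterification pulled to completion by azeotropic removal of water is the standard access to wax esters from a fatty acid and a primary fatty alcohol, a catalytic sulfonic acid in dilute toluene should leave isolated 1,2-disubstituted alkenes where they are, and the alumina pass removes acid, alcohol and hydroperoxide traces that would shorten the life of the ruthenium catalyst.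

**Step 2**
Reactants: 3 erucyl erucate
Product: 4 hexacos-13-en-26-olide (oxacycloheptacos-14-en-2-one), E isomer drawn, accompanied by its Z isomer
Conditions: RuCl2(H2IMes)(PCy3)(=CHPh) (second-generation Grubbs catalyst, 2 × 2.5 mol%), 1,4-benzoquinone (10 mol%), degassed CH2Cl2 (1 mM in 3), 40 °C, Ar; then ethyl vinyl ether, only then concentration; SiO2 (hexane, then hexane/Et2O)
Reagents that add atoms: none
Why: Loss of PCy3 gives the 14-electron ruthenium alkylidene, which adds to one cis alkene of 3 to form a metallacyclobutane, cycloreverts with the metal left on a tethered C13 terminus, and repeats the [2+2] addition and cycloreversion on the second alkene, so that C13=C14 is formed and the two nonylidene halves end up together as octadec-9-ene. The closest known reaction type is ring-closing metathesis of unsaturated wax esters and fatty ketones bearing two internal alkenes, which gives macrocycles with loss of an internal olefin, and cis-1,2-disubstituted fatty alkenes are exchanged readily by this catalyst. The one ring closed is the 27-membered lactone (26 C, 1 O), which closes end to end between the two remote alkene carbons with the new alkene endocyclic, as a strain-free macrocyclisation under thermodynamic control; pairing the four alkene carbons anew within one molecule has only two outcomes, 3 again or 4 plus octadec-9-ene, so the ring size follows from both alkenes lying 13 carbons from the ester. No stereocentre is formed, and the E/Z composition at C13=C14 (E expected to prevail at equilibrium) is irrelevant because step 3 removes it. The selectivity needed is ring against linear and cyclic oligomers and against re-opening by the involatile octadecene; because every alkene present stays active, slow addition cannot replace true dilution, the final total concentration of about 1 mM must lie well below the effective molarity usually assumed for strainless large rings so that the entropy gained by doubling the number of molecules decides the equilibrium, and the catalyst is destroyed with ethyl vinyl ether before any solvent is removed so that the equilibrium cannot slide back on concentration. 1,4-Benzoquinone intercepts ruthenium hydrides and should suppress alkene migration, the only path to ring-contracted or ring-expanded homologues, while the ester, eleven and twelve methylenes from the alkenes, can neither chelate nor deactivate the carbene.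

**Step 3**
Reactants: 4 hexacos-13-en-26-olide (E/Z mixture)
Product: 5 26-hexacosanolide (oxacycloheptacosan-2-one)
Conditions: H2 (1 atm), Pd/C (10 wt% Pd, 5 mol% Pd), EtOAc, rt to 40 °C
Reagents that add atoms: none
Why: Heterogeneous catalytic hydrogenation of an unhindered 1,2-disubstituted alkene is routine, both geometric isomers and any isomer formed by migration on the palladium surface converge on the same saturated ring, and the lactone has no allylic or benzylic C–O bond to lose.

**Compound list**
1 | erucic acid, (13Z)-docos-13-enoic acid | CCCCCCCC/C=C\CCCCCCCCCCCC(=O)O | starting material
2 | erucyl alcohol, (13Z)-docos-13-en-1-ol | CCCCCCCC/C=C\CCCCCCCCCCCCO | starting material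
3 | erucyl erucate, (13Z)-docos-13-en-1-yl (13Z)-docos-13-enoate | CCCCCCCC/C=C\CCCCCCCCCCCC(=O)OCCCCCCCCCCCC/C=C\CCCCCCCC | intermediate
4 | hexacos-13-en-26-olide, oxacycloheptacos-14-en-2-one (E drawn, Z isomer alongside) | O=C1CCCCCCCCCCC/C=C/CCCCCCCCCCCCO1 | intermediate
5 | 26-hexacosanolide, oxacycloheptacosan-2-one | O=C1CCCCCCCCCCCCCCCCCCCCCCCCCO1 | target

Total step count: 3. Longest linear sequence: 3.

**Steps most likely to fail**

Step 2 (highest risk). The exchange may stall at an equilibrium in which re-opening of the ring by the retained C18 olefin and chain growth to oligomers compete with closure. The catalyst may also decay at its very low concentration before equilibrium is reached.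

The fallback sets out from 3 and removes both tails first by ethenolysis (ethene 10 bar, first-generation Grubbs catalyst RuCl2(PCy3)2(=CHPh), toluene, 40 °C). This should give tetradec-13-en-1-yl tetradec-13-enoate F1, from which the dec-1-ene formed is distilled off. F1 is then closed by ring-closing metathesis of its two terminal alkenes (RuCl2(PCy3)2(=CHPh), CH2Cl2, reflux, slow addition, argon sparge).

The co-product is now a gas, so closure is driven by its escape and no longer by dilution alone. This catalyst acts much more slowly on the internal alkene of the product than on terminal alkenes, so slow addition becomes effective. The same C13=C14 bond and the same ring are formed, and the route is rejoined at 4.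

Step 1. The condensation may stop short of completion at 1:1 stoichiometry. Prolonged heating with acid may also start migration of the alkenes along the chain, or addition of the carboxylic acid across them, and either process would later corrupt the ring size.

The fallback sets out from 1 and 2 and forms the other C–O bond of the ester by a Mitsunobu reaction (PPh3, DIAD, THF, 0 °C to rt). The alcohol, not the acid, is activated, and erucate displaces the activated oxygen at the primary carbinol carbon under neutral conditions at room temperature. Trituration with hexane should free the wax ester from the polar residues, and the route is rejoined at 3.

Step 3. Hydrogen uptake may cease early through fouling of the palladium surface by ruthenium, phosphine or quinone residues carried over from step 2, or through crystallisation of the waxy product on the catalyst.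

The fallback sets out from 4 and uses metal-free reduction with diimide generated in the flask (p-toluenesulfonyl hydrazide in excess, NaOAc, DME/H2O, reflux). Diimide transfers two hydrogens to the alkene in a concerted syn fashion and leaves the lactone untouched. The route is rejoined directly at 5.

**Further compounds**
F1 | step 2 | tetradec-13-en-1-yl tetradec-13-enoate | C=CCCCCCCCCCCCC(=O)OCCCCCCCCCCCCC=C
F0 | step 1 | none | none
F0 | step 3 | none | none
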